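Readings and results are calculated with constants of no real substance; scatter was added.

The ratio I start from is time to yield on Thursday's run: 20.0 min for 46% of the solid substrate charged. Carried on to the whole charge, it gives 0.725 h, the clearing time: the time a flask with Thursday's charge of solid substrate needs to turn all of it at Thursday's pace, as read from that one scattered reading.

| flask | solid substrate | reagent | remark | time |
|---|---|---|---|---|
| Thursday's | 0.050 M | 4.5 equiv | run made earlier |  |
| flask | 0.050 M | 3.00 equiv |  | 1.5 h |

Thursday's run (percent of the solid substrate charged)

| time / min | target / % |
|---|---|
| 1.33 | 2 |
| 2.00 | 5 |
| 3.00 | 9 |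
| 5.00 | 11 |
| 8.00 | 16 |
| 12.0 | 30 |
| 20.0 | 46 |

(each reading ± 2 percentage points)

- solid, in amounts per volume of the solution: solid substrate
- at the start none of the solid substrate is in solution

* when, up to 1.5 h, the flask holds most target
* the amount of target, in percent of the solid substrate charged, at that time

In the first instants none of the solid substrate is in solution, so target must wait for dissolving; Thursday's first reading is 2% at 1.33 min.

In the middle of Thursday's run the readings climb by 0.0218 min⁻¹ of the charge between 3.00 min and 20.0 min, close to the overall 0.0230 min⁻¹, although the solid shrinks meanwhile. I read that as dissolving being the rate-limiting step, and this is a bet: a pace scaled by the equivalents of reagent would stretch the clearing time to 1.09 h, but I commit to 0.725 h.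

Near the end of the new flask, turning the whole charge would take 33.3% of the reagent if one reagent goes to each target, so the solid substrate is the limiting reagent. Once it is used, target can hold or fall, so I put the peak at the clearing time. These readings cannot tell how far under 100% of the charge that peak lies.

The forecast says 1.2 h and 88%, reasoning that “the maximum should fall near the point of solid exhaustion”, and its time is later than mine.

The flask peaks at 0.723 h with 86.8% target, against my 0.725 h. Taking Thursday's run from 4.5 equiv to 3.00 equiv of reagent, with nothing else changed, moves its highest target up to its last reading, without the scatter, from 45.9% to 43.2%.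

    solid substrate ⇌ dissolved substrate, rate k1*(cs1 - [dissolved substrate]) while solid is left; crystals form when [dissolved substrate] > cs1 (solubility = 20.0 mM, k = 0.0660 min⁻¹)
    dissolved substrate + reagent → target (k = 6.50 L mol⁻¹ min⁻¹)
    2 dissolved substrate → side product (k = 13.0 L mol⁻¹ min⁻¹)
    reagent → decomposition product (k = 5.10 × 10⁻⁵ min⁻¹)
    target ⇌ isomer of the product (K = 25.0, k = 0.00420 min⁻¹)

A neighbour flask is charged with 0.20 M of solid substrate, at the equivalents and time of the new flask. If its solid substrate goes at the same moles per litre per minute, its clearing time stretches to 2.90 h, longer than the 1.5 h allowed. That leaves 48.3% of its charge at 1.5 h, and the neighbour flask still holds, solid or dissolved, 42%.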